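(The numbers in the tables stem from a simulated flask from invented constants; noise was put on by code.)

The amber run was charged with more solid substrate than the violet run, yet at 90.0 min both hold about the same c(target), 0.0381 M against 0.0364 M. So I reckon in concentration, not in percent.

| flask | solid substrate | remark | time |
|---|---|---|---|
| violet | 0.18 M | run made earlier |  |
| amber | 0.28 M | run made earlier |  |
| flask | 0.37 M |  | 80 min |

| run | time / min | target / % |
|---|---|---|
| violet | 8.00 | 0 |
| violet | 12.0 | 3.2 |
| violet | 20.0 | 3.0 |
| violet | 40.0 | 8.1 |
| violet | 60.0 | 14.8 |
| violet | 90.0 | 20.2 |
| amber | 6.00 | 0 |
| amber | 20.0 | 2.2 |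
| amber | 30.0 | 3.5 |
| amber | 50.0 | 7.2 |
| amber | 80.0 | 11.4 |
| amber | 90.0 | 13.6 |

(standard deviation of a reading: 1 percentage point)

- solid, in amounts per volume of the solution: solid substrate
- at the start none of the solid substrate is in solution

- south: doubling the dissolution coefficient of the solid substrate, all else as stated
- north: doubling the solubility of the solid substrate, all else as stated

- amount of target at 80 min, in percent of the solid substrate charged
- the change that raises the amount of target at 80 min, in percent of the solid substrate charged most ("none" if none brings more than 2 percentage points) (south / north / none)
- amount of target at 80 min, in percent of the solid substrate charged, after south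

I call the c(target) gained per minute, pooled over these two last readings, the output w; it is a zero-order behaviour in the charge, and I read it as 4.14 × 10⁻⁴ M min⁻¹. Over 80 min that gives 0.0331 M, and divided by the flask's charge of 0.37 M it gives me 8.94%.

The forecast, reckoned with a lag and so slightly differently, says 8.8%, names north as the best change and puts 9.5% after south, on the ground that “the rate does not depend on the charge”.

The flask gives 9.14%. North adds 9.1 percentage points and south adds 7.1 points, so the best change is north, and south reaches 16.3%, well above the forecast's value.

    starting material ⇌ target (K = 1.10, k = 0.00230 s⁻¹)
    target ⇌ isomer of the product (K = 0.380, k = 0.00260 s⁻¹)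
    solid substrate ⇌ starting material, rate k3*(cs3 - [starting material]) while solid is left; crystals form when [starting material] > cs3 (solubility = 0.160 M, k = 1.20 × 10⁻⁴ s⁻¹)

The flask's target comes to 0.0338 M, close to what w gave, while 78.1% of its charge is still solid. The neighbouring flask keeps the time but holds 0.22 M of solid substrate. The same w gives the same 0.0331 M, which on this smaller charge is 15.0%. That neighbouring flask gives 15.4%, or 0.0339 M of target, with 63.2% of its charge still solid.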